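**Assumptions (one line each).**
(i) The 4-OH of 1, para to CHO and much more acidic than the 3-OH, alkylates selectively under 1 equiv of base.
(ii) The chiral phosphoric acid (CPA) antipode that gives the (S)-flavan is found by screening both enantiomers.

## Retrosynthetic overview
1. Kazinol B ⇒ cross-metathesis of a 2'-allyl phenol ⇒ aromatic Claisen of the 3'-O-allyl ether (C2' is the only free ortho position).
2. The 3'-O-allyl flavan ⇒ a one-pot relay of two cyclisations on a styrene. Au(I) 6-endo hydroarylation of the aryl 1,1-dimethylpropargyl ether closes the 2,2-dimethylchromene first. A chiral phosphoric acid then drives an inverse-demand oxa-Diels–Alder between the o-quinone methide from 2,4-dihydroxybenzyl alcohol and the styrene, closing the chroman and setting C2 (S).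
3. The styrene ⇐ Wittig ⇐ bis-O-alkylated protocatechualdehyde (4-OH first, then 3-OH).
4. Ring order: chromene, then chroman, both in one pot. The prenyl group is attached last, so the alkenes never see the enantiodetermining conditions.

## Route

**Step 1**
Reactants: 1 (3,4-dihydroxybenzaldehyde), 2 (3-chloro-3-methylbut-1-yne)
Product: 3 (3-hydroxy-4-[(2-methylbut-3-yn-2-yl)oxy]benzaldehyde)
Conditions: 2 (1.5 equiv), DBU (1.0 equiv), CuI (5 mol %), MeCN, 0 °C → rt
Reagents that add atoms: 3-chloro-3-methylbut-1-yne, CC(C)(Cl)C#C (its 2-methylbut-3-yn-2-yl group is incorporated)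
Why: With one equivalent of base only the more acidic 4-phenoxide forms, and Cu-acetylide-assisted substitution of the tertiary propargylic chloride gives the aryl 1,1-dimethylpropargyl ether (Cu-catalysed Williamson-type O-propargylation); excess chloride offsets its partial loss by elimination.

**Step 2**
Reactants: 3, 4 (allyl bromide)
Product: 5 (3-(allyloxy)-4-[(2-methylbut-3-yn-2-yl)oxy]benzaldehyde)
Conditions: 4, K2CO3, DMF, 60 °C
Reagents that add atoms: allyl bromide, C=CCBr
Why: Williamson O-allylation of the remaining phenol; the alkyne, aldehyde and tertiary propargyl ether are untouched.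

**Step 3**
Reactants: 5, 6 (methyltriphenylphosphonium bromide)
Product: 7 (2-(allyloxy)-4-ethenyl-1-[(2-methylbut-3-yn-2-yl)oxy]benzene)
Conditions: 6 (1.1 equiv), KOtBu, THF, 0 °C → rt
Reagents that add atoms: methyltriphenylphosphonium bromide, C[P+](c1ccccc1)(c1ccccc1)c1ccccc1.[Br-] (delivers the =CH2)
Why: Wittig methylenation; the semi-stabilised methylide is not basic enough to deprotonate the terminal alkyne irreversibly, and the allyl and propargyl ethers survive.

**Step 4 (key step, one pot, two rings)**
Reactants: 7, 8 (2,4-dihydroxybenzyl alcohol)
Product: 9 ((2S)-2-[8-(allyloxy)-2,2-dimethyl-2H-chromen-6-yl]chroman-7-ol), formed via the unisolated chromene 10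
Conditions: (i) JohnPhosAu(MeCN)SbF6 (2 mol %), PhCF3, 25 °C, 1 h; (ii) to the same flask add 8 (1.5 equiv), chiral phosphoric acid (TRIP-type, 10 mol %), 4 Å MS, 60 °C, 24 h
Reagents that add atoms: 8, OCc1ccc(O)cc1O (its C7 aryl-CH2 unit is incorporated; the benzylic OH leaves as water)
Why: Proposed new method: Au(I) activates the terminal alkyne of 7, C6 of the arene (the only free ortho carbon of the propargyl ether) attacks 6-endo with gem-dimethyl assistance, and protodeauration gives the 2,2-dimethylchromene 10 (closest known reaction: Au-catalysed hydroarylation of aryl propargyl ethers to 2H-chromenes). The CPA then ionises 8 to the o-quinone methide/2,4-dihydroxybenzyl cation, which adds to the terminal CH2 of the electron-rich styrene of 10. The ortho-OH closes onto the resulting benzylic cation through the H-bonded chiral phosphate, which fixes the face of that carbon as (S) at C2 (closest known reaction: CPA-catalysed inverse-electron-demand oxa-Diels–Alder of o-quinone methides with electron-rich alkenes). The chromene and the chroman both form in this one operation.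

**Step 5**
Reactants: 9
Product: 11 ((2S)-2-(7-allyl-8-hydroxy-2,2-dimethyl-2H-chromen-6-yl)chroman-7-ol)
Conditions: PhNEt2, BHT (cat.), 195 °C, sealed tube, 2 h
Reagents that add atoms: none
Why: Aromatic Claisen [3,3] of the 8-O-allyl ether goes to C7, the only free ortho position, and tautomerisation restores the phenol. The conditions are neutral to basic, so the benzylic C2 ether is not ionised and the stereocentre is untouched.

**Step 6**
Reactants: 11, 12 (2-methylbut-2-ene)
Product: 13 (Kazinol B)
Conditions: Hoveyda–Grubbs II (5 mol %), 12 (20 equiv), CH2Cl2, 40 °C, 12 h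
Reagents that add atoms: 2-methylbut-2-ene, CC=C(C)C (contributes the =CMe2 terminus; propene is lost)
Why: Cross-metathesis of the terminal allyl group with a trisubstituted-alkene donor gives the prenyl group, and the volatile propene drives it. The hindered cis-disubstituted chromene alkene is a poor metathesis substrate, the free phenols are tolerated, and no stereocentre is affected.

## Compound list
1 | 3,4-dihydroxybenzaldehyde | O=Cc1ccc(O)c(O)c1 | starting material
2 | 3-chloro-3-methylbut-1-yne | CC(C)(Cl)C#C | starting material
3 | 3-hydroxy-4-[(2-methylbut-3-yn-2-yl)oxy]benzaldehyde | O=Cc1ccc(OC(C)(C)C#C)c(O)c1 | intermediate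
4 | allyl bromide | C=CCBr | starting material
5 | 3-(allyloxy)-4-[(2-methylbut-3-yn-2-yl)oxy]benzaldehyde | O=Cc1ccc(OC(C)(C)C#C)c(OCC=C)c1 | intermediate
6 | methyltriphenylphosphonium bromide | C[P+](c1ccccc1)(c1ccccc1)c1ccccc1.[Br-] | starting material
7 | 2-(allyloxy)-4-ethenyl-1-[(2-methylbut-3-yn-2-yl)oxy]benzene | C=Cc1ccc(OC(C)(C)C#C)c(OCC=C)c1 | intermediate
8 | 2,4-dihydroxybenzyl alcohol | OCc1ccc(O)cc1O | starting material
9 | (2S)-2-[8-(allyloxy)-2,2-dimethyl-2H-chromen-6-yl]chroman-7-ol | c1c([C@@H]2CCc3ccc(O)cc3O2)cc2c(c1OCC=C)OC(C)(C)C=C2 | intermediate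
10 | 8-(allyloxy)-2,2-dimethyl-6-vinyl-2H-chromene (formed and consumed in Step 4, not isolated) | C=Cc1cc2C=CC(C)(C)Oc2c(OCC=C)c1 | intermediate
11 | (2S)-2-(7-allyl-8-hydroxy-2,2-dimethyl-2H-chromen-6-yl)chroman-7-ol | C=CCc1c([C@@H]2CCc3ccc(O)cc3O2)cc2c(c1O)OC(C)(C)C=C2 | intermediate
12 | 2-methylbut-2-ene | CC=C(C)C | starting material
13 | Kazinol B, (2S)-2-[8-hydroxy-2,2-dimethyl-7-(3-methylbut-2-en-1-yl)-2H-chromen-6-yl]chroman-7-ol | CC(C)=CCc1c([C@@H]2CCc3ccc(O)cc3O2)cc2c(c1O)OC(C)(C)C=C2 | target

## Totals
Total steps: 6. Longest linear sequence: 6 (1 → 3 → 5 → 7 → 9 → 11 → 13); 8 is a commercial convergent partner.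

## Three steps most likely to fail
1. **Step 4 (Au/CPA relay).** The ee of the o-quinone methide/styrene cycloaddition is unproven, the stepwise benzylic cation may lose selectivity, and the Au and CPA may not be compatible in one flask.
   - Fallback: build the flavan stepwise with the stereocentre set by reduction. Convert 3,4-dihydroxyacetophenone as in Steps 1–2 to 3-allyloxy-4-(1,1-dimethylpropargyloxy)acetophenone. Close the chromene with the Au catalyst. Do a Claisen–Schmidt condensation with 2-hydroxy-4-(TBSO)benzaldehyde and reduce the enone C=C chemoselectively. Ru-TsDPEN asymmetric transfer hydrogenation of the diaryl ketone then gives the (R)-carbinol. Intramolecular Mitsunobu closure by the phenol proceeds with inversion to the (S)-flavan, and TBAF removes the silyl group to give 9.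
2. **Step 1 (4-OH-selective propargylation of the catechol).** Over-alkylation or 3-O-alkylation is possible, and the tertiary chloride may eliminate.
   - Fallback: protect the 4-OH selectively as its PMB ether (PMBCl, NaHCO3, NaI, DMF), a well-precedented 4-selective alkylation with a primary electrophile. Allylate the 3-OH and remove the PMB group with TFA/anisole at 0 °C. Then propargylate the sole free phenol, so the hindered tertiary ether goes on last and without any selectivity problem.
3. **Step 6 (cross-metathesis).** The chromene alkene may take part in metathesis, or the phenols may slow the catalyst.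
   - Fallback: use 4-O-TBS-2-hydroxybenzyl alcohol in place of 8 in Step 4, so the 7-OH stays masked. Deallylate the product with Pd(PPh3)4/morpholine to free only the 8-OH. Install the 2-methylbut-3-yn-2-yl ether (CuI, DBU, 3-chloro-3-methylbut-1-yne) and semi-hydrogenate it (Lindlar) to the 1,1-dimethylallyl ether. Claisen rearrangement of that ether at about 195 °C delivers the prenyl group directly at C7, with no metathesis. TBAF then removes the silyl group.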